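**Assumption:** the target has no stereocentre and no stereogenic double bond, so it is one achiral compound and no stereocontrol is needed.

**Retrosynthetic overview**
1. The target comes from its ring B aldehyde; the formyl group is a latent carboxyl, oxidised with chlorite in the last step.
2. The depside aldehyde is cut at the aryl ester C–O bond into 2-heptyl-6-hydroxy-4-methoxybenzoic acid and 2-heptyl-4-hydroxy-6-methoxybenzaldehyde.
3. Both halves come from one aldehyde, 2-heptyl-4,6-dimethoxybenzaldehyde, by complementary mono-demethylation (ortho with BCl3, para with thiolate); that aldehyde comes from Vilsmeier formylation of 1-heptyl-3,5-dimethoxybenzene.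
4. Key C–C disconnection: the benzylic C1'–C2' bond of the heptyl chain. The formyl carbon of 3,5-dimethoxybenzaldehyde, as its N–H hydrazone, acts as a benzyl carbanion equivalent toward 1-bromohexane under nickel catalysis and loses N2, giving the CH2 directly.
5. No ring is built; both benzene rings are bought in 3,5-dimethoxybenzaldehyde.

**Route**

Step 1
Reactants: 1 3,5-dimethoxybenzaldehyde; 2 1-bromohexane
Product: 4 1-heptyl-3,5-dimethoxybenzene, via 3,5-dimethoxybenzaldehyde hydrazone 3 (not isolated)
Conditions: N2H4·H2O (1.2 equiv), THF, rt; then 2, Ni(cod)2 (10 mol %), PMe3 (20 mol %), K3PO4 (2 equiv), 4 Å MS, THF, 60 °C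
Reagents that add atoms: none
Why: Nickel-catalysed alkylation of an N–H hydrazone (carbonyl umpolung, Wolff–Kishner-type denitrogenative C(sp3)–C(sp3) coupling), in which deprotonated 3 reacts at the former formyl carbon as a benzyl carbanion equivalent with the hexylnickel species from oxidative addition of 2 and the resulting diazene loses N2, so two natively electrophilic carbons are joined and the CH2 is obtained with no separate deoxygenation.

Step 2
Reactants: 4 1-heptyl-3,5-dimethoxybenzene
Product: 6 2-heptyl-4,6-dimethoxybenzaldehyde, via Vilsmeier iminium chloride 5 (not isolated)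
Conditions: POCl3 (1.5 equiv), DMF, 0 °C to 70 °C; then H2O
Reagents that add atoms: N,N-dimethylformamide, CN(C)C=O (formyl carbon); water, O (carbonyl oxygen)
Why: Vilsmeier–Haack formylation attacks the position para to one methoxy and ortho to the other, next to the alkyl chain, as it does with 3,5-dimethoxytoluene, because the site between the two methoxy groups is more hindered.

Step 3
Reactants: 6 2-heptyl-4,6-dimethoxybenzaldehyde
Product: 7 2-heptyl-6-hydroxy-4-methoxybenzaldehyde
Conditions: BCl3 (1.2 equiv), CH2Cl2, −78 °C to 0 °C; then H2O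
Reagents that add atoms: none
Why: Chelation-controlled Lewis acid ether cleavage, in which boron bridges the formyl oxygen and the ortho methoxy oxygen so that chloride removes only that methyl group and the para methoxy is untouched at low temperature.

Step 4
Reactants: 7 2-heptyl-6-hydroxy-4-methoxybenzaldehyde
Product: 8 2-heptyl-6-hydroxy-4-methoxybenzoic acid
Conditions: NaClO2, NaH2PO4, 2-methyl-2-butene (20 equiv), t-BuOH/THF/H2O, 0 °C to rt
Reagents that add atoms: sodium chlorite, [Na+].[O-]Cl=O
Why: Lindgren–Kraus–Pinnick oxidation converts the hindered, hydrogen-bonded salicylaldehyde to the acid under buffered conditions, with excess alkene trapping HOCl before it can chlorinate the electron-rich ring.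

Step 5
Reactants: 6 2-heptyl-4,6-dimethoxybenzaldehyde
Product: 9 2-heptyl-4-hydroxy-6-methoxybenzaldehyde
Conditions: NaSEt (2.5 equiv), DMF, 100 °C; then 1 M HCl
Reagents that add atoms: none
Why: Thiolate SN2 demethylation goes preferentially at the methyl ether para to the carbonyl, which is the unhindered one and gives a conjugated phenoxide that blocks a second cleavage; the minor ortho-cleaved isomer is 7 and is fed into step 4.

Step 6
Reactants: 8 2-heptyl-6-hydroxy-4-methoxybenzoic acid; 9 2-heptyl-4-hydroxy-6-methoxybenzaldehyde
Product: 11 4-formyl-3-heptyl-5-methoxyphenyl 2-heptyl-6-hydroxy-4-methoxybenzoate, via mixed trifluoroacetic anhydride 10 (not isolated)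
Conditions: TFAA (3 equiv), toluene, 0 °C to rt; then aq NaHCO3
Reagents that add atoms: none
Why: Depside esterification through the mixed anhydride, in which the electron-rich, doubly ortho-substituted acid is activated towards acyl transfer to the only free, non-chelated phenol (that of 9) while the hydrogen-bonded hydroxyl of 8 stays unacylated.

Step 7
Reactants: 11 4-formyl-3-heptyl-5-methoxyphenyl 2-heptyl-6-hydroxy-4-methoxybenzoate
Product: 12 2-heptyl-4-[(2-heptyl-6-hydroxy-4-methoxybenzoyl)oxy]-6-methoxybenzoic acid
Conditions: NaClO2, NaH2PO4, 2-methyl-2-butene (30 equiv), t-BuOH/THF/H2O, 0 °C to rt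
Reagents that add atoms: sodium chlorite, [Na+].[O-]Cl=O
Why: Lindgren–Kraus–Pinnick oxidation turns the ring B formyl group into the free acid under mildly acidic buffer that leaves the aryl ester, both methyl ethers and the chelated phenol intact, so no carboxyl protecting group is ever needed.

**Compound list**
1 | 3,5-dimethoxybenzaldehyde | COc1cc(C=O)cc(OC)c1 | starting material
2 | 1-bromohexane | CCCCCCBr | starting material
3 | (E)-(3,5-dimethoxybenzylidene)hydrazine (hydrazone of 1) | COc1cc(/C=N/N)cc(OC)c1 | intermediate
4 | 1-heptyl-3,5-dimethoxybenzene | CCCCCCCc1cc(OC)cc(OC)c1 | intermediate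
5 | (2-heptyl-4,6-dimethoxybenzylidene)dimethyliminium chloride | CCCCCCCc1cc(OC)cc(OC)c1C=[N+](C)C.[Cl-] | intermediate
6 | 2-heptyl-4,6-dimethoxybenzaldehyde | CCCCCCCc1cc(OC)cc(OC)c1C=O | intermediate
7 | 2-heptyl-6-hydroxy-4-methoxybenzaldehyde | CCCCCCCc1cc(OC)cc(O)c1C=O | intermediate
8 | 2-heptyl-6-hydroxy-4-methoxybenzoic acid | CCCCCCCc1cc(OC)cc(O)c1C(=O)O | intermediate
9 | 2-heptyl-4-hydroxy-6-methoxybenzaldehyde | CCCCCCCc1cc(O)cc(OC)c1C=O | intermediate
10 | 2-heptyl-6-hydroxy-4-methoxybenzoic trifluoroacetic anhydride | CCCCCCCc1cc(OC)cc(O)c1C(=O)OC(=O)C(F)(F)F | intermediate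
11 | 4-formyl-3-heptyl-5-methoxyphenyl 2-heptyl-6-hydroxy-4-methoxybenzoate | CCCCCCCc1cc(OC)cc(O)c1C(=O)Oc1cc(CCCCCCC)c(C=O)c(OC)c1 | intermediate
12 | 2-heptyl-4-[(2-heptyl-6-hydroxy-4-methoxybenzoyl)oxy]-6-methoxybenzoic acid | CCCCCCCc1cc(OC)cc(O)c1C(=O)Oc1cc(CCCCCCC)c(C(=O)O)c(OC)c1 | target

**Step count:** 7 steps in total. The longest linear sequence is 6 steps (steps 1, 2, 3, 4, 6, 7); the branch through step 5 is 5 steps.

**Three steps most likely to fail**

Step 1 (nickel-catalysed hydrazone alkylation). The risks are N-alkylation of the hydrazone, azine formation, plain Wolff–Kishner reduction to 3,5-dimethoxytoluene, and β-hydride elimination from the hexylnickel species. The ligand and base given are the usual ones for this reaction class and would need screening. The fallback sets out from 1 and comes back at 4. Aldehyde 1 is condensed with propane-1,3-dithiol (BF3·OEt2, CH2Cl2) to 2-(3,5-dimethoxyphenyl)-1,3-dithiane F1. Deprotonation with n-BuLi (THF, −78 °C) gives 2-(3,5-dimethoxyphenyl)-2-lithio-1,3-dithiane F2, which is alkylated with 2 to 2-(3,5-dimethoxyphenyl)-2-hexyl-1,3-dithiane F3. Raney Ni in refluxing ethanol then removes the sulfur and leaves the CH2 of 4.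

Step 5 (para-selective thiolate demethylation). The risk is competing cleavage of the ortho methoxy group. This gives 7, which is still useful but lowers the supply of 9. The fallback sets out from 4 and comes back at 9. Compound 4 is mono-demethylated with NaSEt in DMF at 140 °C to 3-heptyl-5-methoxyphenol F4; the phenoxide formed protects the second ether. Vilsmeier formylation (POCl3, DMF) then goes mainly para to the free hydroxyl through (2-heptyl-4-hydroxy-6-methoxybenzylidene)dimethyliminium chloride F5, which is hydrolysed to 9. The minor regioisomer is again 7 and is separated easily because its chelated hydroxyl makes it much less polar.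

Step 6 (depside coupling with an unprotected salicylic acid). The risks are self-acylation or decarboxylation of 8 and low nucleophilicity of the para-formyl phenol 9. The fallback sets out from 8 and comes back at 11. Acid 8 is treated with acetone, TFAA and trifluoroacetic acid to give 5-heptyl-7-methoxy-2,2-dimethyl-4H-1,3-benzodioxin-4-one F6, which masks the phenol and activates the carboxyl at once. Irradiation at 300 nm in CH2Cl2 in the presence of 9 expels acetone and gives (2-heptyl-4-methoxy-6-oxocyclohexa-2,4-dien-1-ylidene)methanone F7, a quinone ketene. The phenol of 9 traps it to give 11 with the free ortho hydroxyl already in place.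

**Further compounds**
F1 | step 1 | 2-(3,5-dimethoxyphenyl)-1,3-dithiane | COc1cc(cc(OC)c1)C1SCCCS1
F2 | step 1 | 2-(3,5-dimethoxyphenyl)-2-lithio-1,3-dithiane | [Li]C1(SCCCS1)c1cc(OC)cc(OC)c1
F3 | step 1 | 2-(3,5-dimethoxyphenyl)-2-hexyl-1,3-dithiane | CCCCCCC1(SCCCS1)c1cc(OC)cc(OC)c1
F4 | step 5 | 3-heptyl-5-methoxyphenol | CCCCCCCc1cc(O)cc(OC)c1
F5 | step 5 | (2-heptyl-4-hydroxy-6-methoxybenzylidene)dimethyliminium chloride | CCCCCCCc1cc(O)cc(OC)c1C=[N+](C)C.[Cl-]
F6 | step 6 | 5-heptyl-7-methoxy-2,2-dimethyl-4H-1,3-benzodioxin-4-one | CCCCCCCc1cc(OC)cc2OC(C)(C)OC(=O)c12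
F7 | step 6 | (2-heptyl-4-methoxy-6-oxocyclohexa-2,4-dien-1-ylidene)methanone | CCCCCCCC1=CC(OC)=CC(=O)C1=C=O
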